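**Plan**
The tert-butyl ester of the target is cut at C1–C2 and C1–C6 of ring A. C1 with its carboxyl leaves as an acetate unit, and C2–C6 with the side chain remain as a 6-alkyl-2H-pyran-2-one.
The feature that allows this: C2 (OH), C3, C4, C5 and C6 (chain) of ring A are the masked (Z)-5-oxoalk-2-enoyl unit of that pyranone (lactone carbonyl = C2, enol-ether carbon = C6).
The pyranone O–C6 bond is cut back to a (Z)-2-en-4-ynoic acid, its sp2–sp bond to ethyl (Z)-3-iodoacrylate and a terminal alkyne, and the chain to 1,10-dibromodecane, phenylmagnesium bromide and acetylide.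
Forward: chain (steps 1–2), enynoic acid (steps 3–4), pyranone ring (step 5), ring A in one operation (step 6), ester cleavage (step 7).
The target has no stereocentre. The only stereochemical element is the Z double bond of the iodoacrylate, which is kept and supplies the cis geometry both ring closures need.

Key step: step 6

Remark on the chemistry: the target is achiral, so only compounds 6, 7, 8 and 12 carry a stereo descriptor (a Z double bond).

Step 1
Reactants: 1 1,10-dibromodecane; 2 phenylmagnesium bromide
Product: 3 (10-bromodecyl)benzene
Conditions: Li2CuCl4 (3 mol%), THF, -10 °C to rt; 1 in excess (3 equiv), surplus distilled off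
Reagents that add atoms: none
Why: Copper-catalysed cross-coupling of a Grignard reagent with a primary alkyl bromide (Kochi coupling) should replace one bromide by phenyl, and the excess of 1 holds double arylation down.

Step 2
Reactants: 3 (10-bromodecyl)benzene; 4 lithium acetylide–ethylenediamine complex
Product: 5 12-phenyldodec-1-yne
Conditions: LiC≡CH·H2NCH2CH2NH2 (1.5 equiv), DMSO, 10 °C to rt
Reagents that add atoms: none
Why: SN2 alkylation of lithium acetylide by a primary bromide in DMSO is the standard two-carbon extension to a terminal alkyne, and the diamine complex limits elimination and dialkylation.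

Step 3
Reactants: 5 12-phenyldodec-1-yne; 6 ethyl (Z)-3-iodoacrylate
Product: 7 ethyl (Z)-15-phenylpentadec-2-en-4-ynoate
Conditions: PdCl2(PPh3)2 (2 mol%), CuI (4 mol%), Et3N, THF, rt, degassed
Reagents that add atoms: none
Why: Sonogashira coupling of a terminal alkyne with a β-iodoacrylate runs at room temperature with retention of the Z geometry, since oxidative addition and reductive elimination at palladium are stereospecific.

Step 4
Reactants: 7 ethyl (Z)-15-phenylpentadec-2-en-4-ynoate
Product: 8 (Z)-15-phenylpentadec-2-en-4-ynoic acid
Conditions: LiOH, THF/H2O (3:1), 0 °C to rt; then 1 M HCl to pH 3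
Reagents that add atoms: lithium hydroxide, [Li+].[OH-]
Why: Mild saponification of the ethyl ester should leave the enyne and its Z geometry untouched and frees the acid needed for lactonisation.

Step 5
Reactants: 8 (Z)-15-phenylpentadec-2-en-4-ynoic acid
Product: 9 6-(10-phenyldecyl)-2H-pyran-2-one
Conditions: ZnBr2 (15 mol%), THF, rt
Reagents that add atoms: none
Why: ZnBr2-catalysed cycloisomerisation of a (Z)-2-en-4-ynoic acid, in which the carboxyl oxygen adds to the zinc-activated alkyne in the 6-endo-dig mode, should give the 6-alkyl-2-pyranone rather than the 5-exo ylidenebutenolide when the alkyne carries an alkyl group.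

Step 6
Reactants: 9 6-(10-phenyldecyl)-2H-pyran-2-one; 10 tert-butyl acetate
Product: 13 tert-butyl 2-hydroxy-6-(10-phenyldecyl)benzoate, via lithium enolate of tert-butyl acetate 11 (not isolated), via tert-butyl (Z)-3,7-dioxo-17-phenylheptadec-4-enoate 12 (not isolated)
Conditions: LiN(i-Pr)2 (2.5 equiv), 10 (2.6 equiv), THF, -78 °C; add 9, -78 to -30 °C; then MeOH, -30 °C to rt; AcOH quench
Reagents that add atoms: none
Why: Proposed new method: the hard lithium ester enolate 11 should add to the enol-lactone carbonyl C2 of 9, the tetrahedral alkoxide collapses with the ring oxygen leaving as a dienolate, and a second equivalent of 11 deprotonates the new β-keto ester, so that open-chain 12 is held as a delocalised dianion that resists a second addition. Methanol then allows proton exchange to the monoanion in which C6 of 12 is protonated; its β-keto ester enolate carbon C2 attacks the C7 ketone, E1cB loss of water and enolisation of the resulting cyclohexadienone give the phenol, and aromatisation makes the sequence irreversible. The closest known reaction types are the conversion of pyrylium salts into benzenes by carbanions, carbanion-induced ring transformations of activated 2H-pyran-2-ones and the base-mediated aldol aromatisation of polyketo esters. Ring A closes in the 6-(enolendo)-exo-trig mode, helped by the cis C4=C5 bond of 12 inherited from the pyranone, and no stereocentre is formed. The step needs carbonyl addition to win over conjugate addition at C4 or C6 of 9 and over deprotonation of the chain CH2 next to C6, which a lithium counter-ion in THF at -78 °C, a slight excess of ester over amide (no free LiN(i-Pr)2) and the alkyl group shielding C6 should secure. The tert-butyl ester is chosen so that the rival Claisen closure of C6 of 12 onto the ester carbonyl, which would lead to a 2,4-dihydroxyphenyl ketone, stays slow.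

Step 7
Reactants: 13 tert-butyl 2-hydroxy-6-(10-phenyldecyl)benzoate
Product: 14 2-hydroxy-6-(10-phenyldecyl)benzoic acid
Conditions: CF3CO2H/CH2Cl2 (1:3), 0 °C to rt; evaporate below 30 °C
Reagents that add atoms: none
Why: Acidolysis of the tert-butyl ester (alkyl–oxygen cleavage with loss of 2-methylpropene) should free the hindered, di-ortho-substituted acid without forcing saponification, and the low temperature avoids decarboxylation of the salicylic acid.

**Compound list**
1 | 1,10-dibromodecane | BrCCCCCCCCCCBr | starting material
2 | phenylmagnesium bromide | Br[Mg]c1ccccc1 | starting material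
3 | (10-bromodecyl)benzene | BrCCCCCCCCCCc1ccccc1 | intermediate
4 | lithium acetylide–ethylenediamine complex | [Li]C#C.NCCN | starting material
5 | 12-phenyldodec-1-yne | C#CCCCCCCCCCCc1ccccc1 | intermediate
6 | ethyl (Z)-3-iodoacrylate | CCOC(=O)/C=C\I | starting material
7 | ethyl (Z)-15-phenylpentadec-2-en-4-ynoate | CCOC(=O)/C=C\C#CCCCCCCCCCCc1ccccc1 | intermediate
8 | (Z)-15-phenylpentadec-2-en-4-ynoic acid | OC(=O)/C=C\C#CCCCCCCCCCCc1ccccc1 | intermediate
9 | 6-(10-phenyldecyl)-2H-pyran-2-one | O=c1cccc(CCCCCCCCCCc2ccccc2)o1 | intermediate
10 | tert-butyl acetate | CC(=O)OC(C)(C)C | starting material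
11 | lithium enolate of tert-butyl acetate (lithium 1-tert-butoxyethenolate; not isolated) | [Li]OC(=C)OC(C)(C)C | intermediate
12 | tert-butyl (Z)-3,7-dioxo-17-phenylheptadec-4-enoate (not isolated; present as its lithium enolates) | CC(C)(C)OC(=O)CC(=O)/C=C\CC(=O)CCCCCCCCCCc1ccccc1 | intermediate
13 | tert-butyl 2-hydroxy-6-(10-phenyldecyl)benzoate | CC(C)(C)OC(=O)c1c(O)cccc1CCCCCCCCCCc1ccccc1 | intermediate
14 | 2-hydroxy-6-(10-phenyldecyl)benzoic acid | O=C(O)c1c(O)cccc1CCCCCCCCCCc1ccccc1 | target

**Step count**
Total steps: 7. Longest linear sequence: 7 steps (from 1 and 2 to 14).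

**Steps most likely to fail**

Step 6, the ring transformation without direct precedent. The enolate may add in conjugate fashion or merely deprotonate the chain CH2 at C6 of 9. The ring-opened dianion may also isomerise to the extended E form, or reclose on oxygen to a 2H-pyran-2-ylidene acetate, instead of passing through the aldol. The fallback uses known chemistry, leaves the pyranone route, sets out from bromide 3 and rejoins the route at target 14. Zinc insertion into 3 (Zn dust, LiCl, THF, 50 °C) gives (10-phenyldecyl)zinc bromide F1. Commercial 5-hydroxy-2,2-dimethyl-4H-1,3-benzodioxin-4-one (CC1(C)OC(=O)c2c(O)cccc2O1) is converted with (CF3SO2)2O and pyridine in CH2Cl2 into 2,2-dimethyl-4-oxo-4H-1,3-benzodioxin-5-yl trifluoromethanesulfonate F2. Negishi coupling of the two (Pd(OAc)2, SPhos, THF, rt to 50 °C) should give 2,2-dimethyl-5-(10-phenyldecyl)-4H-1,3-benzodioxin-4-one F3. KOH in DMSO/H2O at 80 °C followed by HCl opens the acetonide to 14.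

Step 5. The acid may cyclise in the 5-exo-dig mode to the ylidenebutenolide, or the enynoic acid may lose its Z geometry (this can already happen in step 4), so that lactonisation stalls. The fallback sets out from ester 7, bypasses acid 8 and returns at pyranone 9. Iodocyclisation of 7 with ICl in CH2Cl2 at rt should give 5-iodo-6-(10-phenyldecyl)-2H-pyran-2-one F4: the ester carbonyl oxygen attacks the iodonium-activated alkyne 6-endo and the ethyl group is lost as chloroethane. Hydrodeiodination with Bu3SnH and catalytic Pd(PPh3)4 in THF then gives 9.

Step 1. A second arylation of the product bromide would give 1,10-diphenyldecane, and the aryl Grignard may couple sluggishly and homocouple to biphenyl, which makes purification of 3 difficult. The fallback sets out from 2 and returns at 3. Li2CuCl4-catalysed coupling of 2 with commercial 10-bromodec-1-ene (C=CCCCCCCCCBr), which has only one leaving group, gives (dec-9-en-1-yl)benzene F5. Radical-chain anti-Markovnikov addition of HBr (HBr, dibenzoyl peroxide, hexane, 0 °C) then gives 3.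

**Further compounds**
F1 | step 6 | (10-phenyldecyl)zinc bromide | Br[Zn]CCCCCCCCCCc1ccccc1
F2 | step 6 | 2,2-dimethyl-4-oxo-4H-1,3-benzodioxin-5-yl trifluoromethanesulfonate | CC1(C)OC(=O)c2c(OS(=O)(=O)C(F)(F)F)cccc2O1
F3 | step 6 | 2,2-dimethyl-5-(10-phenyldecyl)-4H-1,3-benzodioxin-4-one | CC1(C)OC(=O)c2c(CCCCCCCCCCc3ccccc3)cccc2O1
F4 | step 5 | 5-iodo-6-(10-phenyldecyl)-2H-pyran-2-one | O=c1ccc(I)c(CCCCCCCCCCc2ccccc2)o1
F5 | step 1 | (dec-9-en-1-yl)benzene | C=CCCCCCCCCc1ccccc1
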